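**Plan**

1. Retrosynthesis: the O–Si bond at O6 is cut first, the C3=C4 olefin is traced back to a C4 ketone, and then the C2–C1′ bond between the pyran ring and the C16 side chain is cut. This leaves a flat 2-methylchromone and a C16 alkylmagnesium bromide.
2. Enabling feature: C2 lies between ring oxygen O1 and the C3=C4 bond that is conjugated to the arene. With an oxygen placed temporarily on C4, the pyran ring (O1, C2, C3, C4, C4a, C8a) is a γ-pyrone, which O-silylation turns into an aromatic 4-silyloxybenzopyrylium that is open to attack at C2 only.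
3. Forward: the benzopyranone ring is built on 2,5-dimethylhydroquinone (C-acetylation, Claisen condensation and cyclodehydration) and the chain is cut out of natural phytol (ozonolysis, Baeyer–Villiger, bromide). The two are joined at C2 by a copper-catalysed enantioselective alkyl addition; the C4 oxygen is then turned into the C3=C4 olefin and the silyl group removed.
4. Stereochemistry: C4′ and C8′ (R,R) are bought with (7R,11R)-phytol and never touched. C2 (S) is set in the coupling by the chiral copper–diphosphine catalyst and keeps the descriptor S in all later compounds.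

Key step: step 7

Locants: chromene O1, C2, C3, C4, C4a, C5–C8, C8a; side chain C1′–C13′.
Assumption: natural-source phytol with the 7R,11R configuration is taken as commercial; its alkene geometry does not matter because that bond is cleaved in step 1.
Assumption: the sense of induction of the ligand on this new substrate class cannot be assigned in advance; the Ph-BPE enantiomer that leads to 14 is to be identified by a trial with a simple alkylmagnesium bromide.

**Route**

Step 1
Reactants: 1 (2E,7R,11R)-3,7,11,15-tetramethylhexadec-2-en-1-ol (phytol)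
Product: 2 (6R,10R)-6,10,14-trimethylpentadecan-2-one
Conditions: O3, CH2Cl2/MeOH, −78 °C; then Me2S, −78 °C to rt
Reagents that add atoms: ozone, O=[O+][O-]
Why: Ozonolysis with reductive work-up cleaves the trisubstituted C2=C3 bond of phytol to the methyl ketone, and the two methyl-bearing stereocentres are remote from the reacting site and should stay R,R.

Step 2
Reactants: 2 (6R,10R)-6,10,14-trimethylpentadecan-2-one
Product: 4 (4R,8R)-4,8,12-trimethyltridecan-1-ol, via trimethyltridecyl acetate 3 (not isolated)
Conditions: mCPBA, TFA, CH2Cl2, rt; aq. Na2SO3 wash; then K2CO3 (cat.), MeOH, rt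
Reagents that add atoms: mCPBA, OOC(=O)c1cccc(Cl)c1
Why: Baeyer–Villiger oxidation, in which the primary alkyl group migrates in preference to methyl, should give the acetate, and methanolysis (transesterification) then frees the C16 alcohol without touching any stereocentre.

Step 3
Reactants: 4 (4R,8R)-4,8,12-trimethyltridecan-1-ol
Product: 5 (4R,8R)-1-bromo-4,8,12-trimethyltridecane
Conditions: CBr4, PPh3, CH2Cl2, 0 °C
Reagents that add atoms: carbon tetrabromide, BrC(Br)(Br)Br
Why: Appel bromination of a primary alcohol under neutral conditions (SN2 at the CH2 group) should leave the remote stereocentres untouched.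

Step 4
Reactants: 6 2,5-dimethylbenzene-1,4-diol
Product: 7 1-(2,5-dihydroxy-3,6-dimethylphenyl)ethan-1-one
Conditions: AcOH, BF3·OEt2, 110 °C, Ar; then aq. NaOAc
Reagents that add atoms: acetic acid, CC(=O)O
Why: BF3-mediated Friedel–Crafts C-acetylation (O-acylation and Fries rearrangement) ortho to a hydroxyl should give one regioisomer because the two free ring positions are equivalent by symmetry, and the acetyl group deactivates the ring against a second acylation.

Step 5
Reactants: 7 1-(2,5-dihydroxy-3,6-dimethylphenyl)ethan-1-one
Product: 9 6-hydroxy-2,5,8-trimethyl-4H-chromen-4-one, via aryl 1,3-diketone 8 (not isolated)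
Conditions: NaH (5 equiv), EtOAc, THF, reflux; then conc. HCl, AcOH, 90 °C
Reagents that add atoms: ethyl acetate, CCOC(C)=O
Why: Crossed Claisen condensation of the methyl ketone enolate (formed beside the two phenoxides) with ethyl acetate should give the 1,3-diketone, and acid-catalysed cyclodehydration through the ortho hydroxyl closes the γ-pyrone ring (classical 2-methylchromone synthesis).

Step 6
Reactants: 9 6-hydroxy-2,5,8-trimethyl-4H-chromen-4-one
Product: 10 2,5,8-trimethyl-6-(triisopropylsilyloxy)-4H-chromen-4-one
Conditions: TIPSCl, imidazole, DMF, 40 °C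
Reagents that add atoms: triisopropylsilyl chloride, CC(C)[Si](Cl)(C(C)C)C(C)C
Why: Silylation of the only free hydroxyl masks the acidic phenol from the Grignard reagent, and the aryl triisopropylsilyl ether should tolerate the Lewis acid, hydride and acid steps that follow.

Step 7
Reactants: 5 (4R,8R)-1-bromo-4,8,12-trimethyltridecane; 10 2,5,8-trimethyl-6-(triisopropylsilyloxy)-4H-chromen-4-one
Product: 14 (2S)-2,5,8-trimethyl-2-[(4R,8R)-4,8,12-trimethyltridecyl]-6-(triisopropylsilyloxy)chroman-4-one, via Grignard reagent 11 (not isolated), via silyloxybenzopyrylium triflate 12 (not isolated), via silyl enol ether 13 (not isolated)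
Conditions: (a) 5, Mg, Et2O, reflux; (b) 10, TMSOTf (1.5 equiv), CH2Cl2, rt; then CuBr·SMe2 (5 mol%), Ph-BPE (6 mol%; ligand enantiomer chosen for the 2S product), −78 °C, slow addition of 11 (1.5 equiv); (c) 1 M HCl, THF, 0 °C
Reagents that add atoms: none
Why: Proposed new method: TMSOTf O-silylates the γ-pyrone carbonyl of 10 to the aromatic 4-silyloxybenzopyrylium 12, whose C4 is blocked by the siloxy group and whose C2 is the only open electrophilic carbon; the alkyl group of 11 passes to the chiral Cu(I)–diphosphine, the alkylcopper binds the C2=C3 π-bond, and oxidative addition followed by reductive elimination forms C2–C1′ and leaves silyl enol ether 13, which mild acid hydrolyses to 14. The closest known reaction types are the Lewis-acid-assisted Cu/diphosphine-catalysed conjugate addition of Grignard reagents to 2-unsubstituted chromones and 4-quinolones (tertiary centre), the Cu-catalysed enantioselective alkynylation of chromone-derived silyloxybenzopyrylium ions, and the Cu-catalysed Grignard addition to 3-methylcyclohexenone that gives quaternary centres; new here is the transfer of an sp3 alkyl group to a 2-alkyl benzopyrylium to give a tetrasubstituted C–O centre. No ring is closed in this step. The new stereocentre C2 should be set by the catalyst, which selects one face of the planar cation (ligand control; the chain stereocentres at C4′ and C8′ are too remote to interfere), and it should be kept because the product is held as silyl enol ether 13, which cannot open by retro-oxa-Michael reaction. The step needs addition at C2 over attack at C4 (secured by the 4-siloxy group and the soft copper nucleophile) and addition over deprotonation of the acidic 2-methyl group (countered by −78 °C and slow addition of 11; deprotonated material should return 10 on work-up).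

Step 8
Reactants: 14 (2S)-2,5,8-trimethyl-2-[(4R,8R)-4,8,12-trimethyltridecyl]-6-(triisopropylsilyloxy)chroman-4-one
Product: 15 (2S)-2,5,8-trimethyl-2-[(4R,8R)-4,8,12-trimethyltridecyl]-6-(triisopropylsilyloxy)chroman-4-ol (both C4 epimers)
Conditions: NaBH4, CeCl3·7H2O, MeOH/THF, −20 °C
Reagents that add atoms: none
Why: Luche reduction (1,2-reduction of the aryl ketone under nearly neutral conditions) should avoid base-induced retro-oxa-Michael opening that could erode C2; the new C4 carbinol centre is not controlled and is removed in the next step.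

Step 9
Reactants: 15 (2S)-2,5,8-trimethyl-2-[(4R,8R)-4,8,12-trimethyltridecyl]-6-(triisopropylsilyloxy)chroman-4-ol
Product: 16 triisopropyl{[(2S)-2,5,8-trimethyl-2-[(4R,8R)-4,8,12-trimethyltridecyl]-2H-chromen-6-yl]oxy}silane
Conditions: p-TsOH·H2O (5 mol%), 4 Å MS, PhMe, 45 °C, dark
Reagents that add atoms: none
Why: Acid-catalysed E1 dehydration through the benzylic C4 cation, stabilised by the ortho ring oxygen, should place the double bond at C3=C4 in conjugation with the arene; the quaternary C2 takes no part, and mild temperature and exclusion of light guard against electrocyclic ring opening of the 2H-chromene.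

Step 10
Reactants: 16 triisopropyl{[(2S)-2,5,8-trimethyl-2-[(4R,8R)-4,8,12-trimethyltridecyl]-2H-chromen-6-yl]oxy}silane
Product: 17 (2S)-2,5,8-trimethyl-2-[(4R,8R)-4,8,12-trimethyltridecyl]-2H-chromen-6-ol
Conditions: TBAF, AcOH, THF, 0 °C, Ar, dark
Reagents that add atoms: none
Why: Fluoride-induced cleavage of the aryl silyl ether, buffered with acetic acid and run under argon, should free the phenol without oxidation of the electron-rich ring or change at C2.

**Compound list**

1 | (2E,7R,11R)-3,7,11,15-tetramethylhexadec-2-en-1-ol (phytol) | OC/C=C(\C)CCC[C@H](C)CCC[C@H](C)CCCC(C)C | starting material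
2 | (6R,10R)-6,10,14-trimethylpentadecan-2-one | CC(=O)CCC[C@H](C)CCC[C@H](C)CCCC(C)C | intermediate
3 | (4R,8R)-4,8,12-trimethyltridecyl acetate | CC(=O)OCCC[C@H](C)CCC[C@H](C)CCCC(C)C | intermediate
4 | (4R,8R)-4,8,12-trimethyltridecan-1-ol | OCCC[C@H](C)CCC[C@H](C)CCCC(C)C | intermediate
5 | (4R,8R)-1-bromo-4,8,12-trimethyltridecane | BrCCC[C@H](C)CCC[C@H](C)CCCC(C)C | intermediate
6 | 2,5-dimethylbenzene-1,4-diol | Cc1cc(O)c(C)cc1O | starting material
7 | 1-(2,5-dihydroxy-3,6-dimethylphenyl)ethan-1-one | CC(=O)c1c(C)c(O)cc(C)c1O | intermediate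
8 | 1-(2,5-dihydroxy-3,6-dimethylphenyl)butane-1,3-dione | CC(=O)CC(=O)c1c(C)c(O)cc(C)c1O | intermediate
9 | 6-hydroxy-2,5,8-trimethyl-4H-chromen-4-one | Cc1cc(O)c(C)c2c(=O)cc(C)oc12 | intermediate
10 | 2,5,8-trimethyl-6-(triisopropylsilyloxy)-4H-chromen-4-one | Cc1cc(O[Si](C(C)C)(C(C)C)C(C)C)c(C)c2c(=O)cc(C)oc12 | intermediate
11 | [(4R,8R)-4,8,12-trimethyltridecyl]magnesium bromide | Br[Mg]CCC[C@H](C)CCC[C@H](C)CCCC(C)C | intermediate
12 | 2,5,8-trimethyl-6-(triisopropylsilyloxy)-4-(trimethylsilyloxy)chromenylium trifluoromethanesulfonate | Cc1cc(O[Si](C(C)C)(C(C)C)C(C)C)c(C)c2c(O[Si](C)(C)C)cc(C)[o+]c12.[O-]S(=O)(=O)C(F)(F)F | intermediate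
13 | triisopropyl{[(2S)-2,5,8-trimethyl-2-[(4R,8R)-4,8,12-trimethyltridecyl]-4-(trimethylsilyloxy)-2H-chromen-6-yl]oxy}silane | Cc1cc(O[Si](C(C)C)(C(C)C)C(C)C)c(C)c2c1O[C@@](C)(CCC[C@H](C)CCC[C@H](C)CCCC(C)C)C=C2O[Si](C)(C)C | intermediate
14 | (2S)-2,5,8-trimethyl-2-[(4R,8R)-4,8,12-trimethyltridecyl]-6-(triisopropylsilyloxy)chroman-4-one | Cc1cc(O[Si](C(C)C)(C(C)C)C(C)C)c(C)c2c1O[C@@](C)(CCC[C@H](C)CCC[C@H](C)CCCC(C)C)CC2=O | intermediate
15 | (2S)-2,5,8-trimethyl-2-[(4R,8R)-4,8,12-trimethyltridecyl]-6-(triisopropylsilyloxy)chroman-4-ol (both C4 epimers) | Cc1cc(O[Si](C(C)C)(C(C)C)C(C)C)c(C)c2c1O[C@@](C)(CCC[C@H](C)CCC[C@H](C)CCCC(C)C)CC2O | intermediate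
16 | triisopropyl{[(2S)-2,5,8-trimethyl-2-[(4R,8R)-4,8,12-trimethyltridecyl]-2H-chromen-6-yl]oxy}silane | Cc1cc(O[Si](C(C)C)(C(C)C)C(C)C)c(C)c2c1O[C@@](C)(CCC[C@H](C)CCC[C@H](C)CCCC(C)C)C=C2 | intermediate
17 | (2S)-2,5,8-trimethyl-2-[(4R,8R)-4,8,12-trimethyltridecyl]-2H-chromen-6-ol | Cc1cc(O)c(C)c2c1O[C@@](C)(CCC[C@H](C)CCC[C@H](C)CCCC(C)C)C=C2 | target

**Step count and risks**

Total step count: 10.
Longest linear sequence: 7 steps (steps 1, 2, 3, 7, 8, 9, 10); the arene branch (steps 4, 5, 6) joins at step 7.

Steps most likely to fail:

Step 7 (bears the new-method label). The Grignard reagent may deprotonate the acidic 2-methyl group of the benzopyrylium instead of adding, or the catalyst may discriminate the two faces of the cation poorly, so that conversion or the configuration at C2 is unsatisfactory. The fallback uses a Kabbe condensation, which forms O1–C2 and C2–C3 instead of C2–C1′. It sets out from 2 and 7: heating both with pyrrolidine in toluene with removal of water (aldol-type condensation of the two ketones, then intramolecular oxa-Michael addition) should give 6-hydroxy-2,5,8-trimethyl-2-[(4R,8R)-4,8,12-trimethyltridecyl]chroman-4-one F1 as both C2 epimers. Silylation (TIPSCl, imidazole, DMF) should give the silyl ether F2, again as both C2 epimers, and preparative HPLC on a chiral stationary phase would deliver the 2S epimer, which is 14, where the route is rejoined. Control of C2 is given up in this fallback and replaced by the separation.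

Step 9. The electron-rich chromene may dimerise or add back the acid-generated C4 cation under the dehydration conditions, or elimination may stall. The fallback avoids the cation and sets out from 14: kinetic enolisation at C3 (KHMDS, THF, −78 °C, where retro-oxa-Michael opening should be slow) and trapping with N-(5-chloro-2-pyridyl)bis(trifluoromethanesulfonimide) should give (2S)-2,5,8-trimethyl-2-[(4R,8R)-4,8,12-trimethyltridecyl]-6-(triisopropylsilyloxy)-2H-chromen-4-yl trifluoromethanesulfonate F3. Palladium-catalysed formate reduction of the enol triflate (Pd(OAc)2, PPh3, Bu3N, HCO2H, DMF, 40 °C) should then give 16, where the route is rejoined; steps 8 and 9 are replaced.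

Step 5. The trianion of 7 may be poorly soluble and react sluggishly, ethyl acetate may self-condense, or cyclodehydration may be incomplete. The fallback reverses the order of protection and ring formation and uses an amide-acetal annulation under neutral conditions. It sets out from 7: selective silylation of the non-chelated hydroxyl (TIPSCl, imidazole, DMF) should give 1-[2-hydroxy-3,6-dimethyl-5-(triisopropylsilyloxy)phenyl]ethan-1-one F4. Condensation with N,N-dimethylacetamide dimethyl acetal (toluene, 110 °C) should give the enaminone (E)-3-(dimethylamino)-1-[2-hydroxy-3,6-dimethyl-5-(triisopropylsilyloxy)phenyl]but-2-en-1-one F5, and acid-promoted cyclisation (p-TsOH, CH2Cl2) with loss of the amine should give 10, where the route is rejoined; steps 5 and 6 are replaced.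

Further compounds
F1 | step 7 | 6-hydroxy-2,5,8-trimethyl-2-[(4R,8R)-4,8,12-trimethyltridecyl]chroman-4-one (both C2 epimers) | Cc1cc(O)c(C)c2c1OC(C)(CCC[C@H](C)CCC[C@H](C)CCCC(C)C)CC2=O
F2 | step 7 | 2,5,8-trimethyl-2-[(4R,8R)-4,8,12-trimethyltridecyl]-6-(triisopropylsilyloxy)chroman-4-one (both C2 epimers) | Cc1cc(O[Si](C(C)C)(C(C)C)C(C)C)c(C)c2c1OC(C)(CCC[C@H](C)CCC[C@H](C)CCCC(C)C)CC2=O
F3 | step 9 | (2S)-2,5,8-trimethyl-2-[(4R,8R)-4,8,12-trimethyltridecyl]-6-(triisopropylsilyloxy)-2H-chromen-4-yl trifluoromethanesulfonate | Cc1cc(O[Si](C(C)C)(C(C)C)C(C)C)c(C)c2c1O[C@@](C)(CCC[C@H](C)CCC[C@H](C)CCCC(C)C)C=C2OS(=O)(=O)C(F)(F)F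
F4 | step 5 | 1-[2-hydroxy-3,6-dimethyl-5-(triisopropylsilyloxy)phenyl]ethan-1-one | CC(=O)c1c(C)c(O[Si](C(C)C)(C(C)C)C(C)C)cc(C)c1O
F5 | step 5 | (E)-3-(dimethylamino)-1-[2-hydroxy-3,6-dimethyl-5-(triisopropylsilyloxy)phenyl]but-2-en-1-one | CN(C)/C(C)=C/C(=O)c1c(C)c(O[Si](C(C)C)(C(C)C)C(C)C)cc(C)c1O
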